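Remark: the target has no stereocentre and its diaryl ether bonds are taken to rotate freely, so no stereodescriptor is needed; 4-bromo-3,5-dimethoxybenzaldehyde and 2-iodo-1,3,5-trimethoxybenzene are taken as purchasable.

## Analysis of the target

The target is a linear chain of eight benzene rings, lettered A to H from the 2,4,6-trihydroxyphenyl end, joined by seven diaryl ether oxygens and carrying 21 free hydroxyl groups, so that 35 of its 48 ring carbons bear oxygen. There is no stereocentre, and the problem is one of connectivity alone. Rings B, D and F have ether oxygens on C1 and C4 and hydroxyls on C3 and C5, so the C4 oxygen sits between two oxygenated carbons. Rings C, E and G have ether oxygens on the neighbouring carbons C1 and C6 and a vicinal triol on C3 to C5, while rings A and H are the phloroglucinol and pyrogallol ends. The free polyphenol, with four pyrogallol-type rings, is easily oxidised by air, so it is released last and all hydroxyls travel as methyl ethers. The difficulty is that every ether bond lies next to one or two oxygenated carbons, where copper couplings of hindered phenols are weak, and that no late electrophilic reagent can tell the eight electron-rich rings apart. The strategy rests on ring G: its ether oxygens on C1 (to ring F) and C6 (to ring H), beside the oxygenated carbons C3 to C5, form the 1,2-difunctionalisation pattern of 3,4,5-trimethoxybenzyne 24, so the hindered oxygen of ring F can be added to C1 while C6 is marked with iodine for ring H.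

## Retrosynthetic reasoning

**27 to 26.** The 21 O–H bonds are traced back to O–CH3 bonds. Methyl is the one group that survives fluoride, a hydride base, copper with phosphate at 90 to 100 °C, peracid and hydrogenolysis, and it adds little bulk beside the hindered ether positions. The forward step must cleave 21 alkyl–oxygen bonds and none of the seven aryl–oxygen–aryl bonds. A boron Lewis acid does this, because only the methyl carbons are open to attack by bromide.

**26 to 25 and 1.** The bond between C6 of ring G and the oxygen of ring H is cut. The hindered carbon then lies on the electrophile (iodide 25), and the nucleophile 1 keeps two free ortho positions, which is the combination copper coupling tolerates. Cutting the other bond of that oxygen would require a hindered phenol on ring G as nucleophile.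

**25 to 22 and 6 (through 23 and 24).** Both bonds at the two neighbouring carbons of ring G are cut together: the bond from the ring F oxygen to C1 and the C6–I bond. Ring G becomes aryne 24, released from 6; the oxygen becomes that of phenoxide 23, made from 22; and iodine comes from a donor. The cut is placed here for two reasons. The hydroxyl of 22 sits between two methoxy groups, a phenol that copper handles poorly but a strained aryne accepts. And the iodine cannot be introduced afterwards, because on any ether made from 22 an electrophile would choose the free positions of ring A or of rings B to F first. The forward reaction must deliver oxygen to the aryne carbon remote from the flanking methoxy group and must iodinate the aryl anion faster than anything protonates it.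

**22 to 21, then to 19 and 20.** The free hydroxyl of 22 is carried as the benzyl ether 21, which hydrogenolysis opens without touching methyl ethers. 21 is cut between C1 of ring A and its oxygen into iodide 20 and phenol 19. Again the ring with two ortho substituents is the iodide, and the hydroxyl of 19 has two free ortho positions. The six-ring chain is grown from ring F towards ring A so that each pair of rings of type B/C and D/E enters as the same pre-iodinated block 9. Nothing before the key step then goes beyond established reactions.

**19 to 17, then to 16 and 9.** The hydroxyl on C1 of ring B is traced back to the formyl group of 17 (Baeyer–Villiger oxidation and cleavage of the formate). 17 is cut between C6 of ring C and the oxygen of ring D into iodide 9 and phenol 16. The formyl group masks the phenol, so that 9 cannot couple with itself.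

**16 to 14, then to 13 and 9.** The same two operations are repeated one unit further: 16 comes from aldehyde 14, and 14 from 9 and 13 by the bond between C6 of ring E and the oxygen of ring F. 13 supplies ring F with its C4 oxygen benzylated.

**9 to 8, then to 1 and 7.** 9 is cut at the C–I bond to 8, and 8 at the bond between C4 of the formyl-bearing ring and the oxygen of 1. The carbon between two methoxy groups is again the electrophile, here bromide 7 with its activating para formyl group, and 1 keeps both ortho positions free. Iodination after the coupling is possible only at this size: the formyl group makes the ring from 7 much poorer than the trimethoxyphenoxy ring, whose two free positions are equivalent. On the seven-ring stage no such bias exists, which is why ring G is made from the aryne.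

**13 to 11 to 10; 6 to 3 to 2 to 1.** The ring F unit 13 comes from 10 by benzylation (11) and Baeyer–Villiger oxidation. The aryne precursor 6 comes from 1 by ortho-bromination (2), O-silylation (3), silyl migration from oxygen to carbon, and triflation. This places silicon on the carbon between the oxygen and a methoxy group and so fixes where the triple bond of 24 forms.

## Alternatives that were turned down

**Alternative 1: ring A by Claisen cyclisation of a triketide.** Ring A is cut between its ether carbon and a neighbouring hydroxyl carbon, back to the open-chain ester A1, which already holds the ring B oxygen as an α-aryloxy ketone. In the forward step the C6 carbanion of A1 acylates the ester carbon and the triketone enolises to the phloroglucinol A2.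
- For: the oxygen between rings A and B is set by simple alkylation of an unhindered phenol, so no coupling at a ring with two ortho substituents is needed. On this one bond it is stronger than the copper coupling of 20 in step 12.
- Against: C6 of A1 is the least acidic of its three methylene groups, since C2 and C4 each lie between two carbonyls, and 3,5-dioxo esters tend to lactonise through oxygen to pyranones instead. A2 then has three free hydroxyls to methylate. Above all, the alternative solves the easiest of the seven ether bonds at a cost of four to five steps and leaves the bonds around rings C, E and G untouched.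
- Comparison: the chosen route buys ring A as 20 and spends its effort on the motif that recurs three times.

**Alternative 2: ring B by Danheiser benzannulation.** Ring B is cut at two C–C bonds into the cyclobutenone A3, which carries ring C, and the aryl ynol ether A4, which carries ring A. On heating, A3 opens to a vinylketene, adds A4, and the resulting dienylketene closes to the phenol A5.
- For: the hindered oxygen on C4 of ring B and both of its oxygenated neighbours are fixed by the pericyclic sequence, with no hindered C–O coupling. A5 also emerges with bromine on C6 of ring C, giving in one step what 8 and 9 need two steps for. On that point it is stronger.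
- Against: A3 needs an aryloxy group on the saturated carbon of a cyclobutenone, and A4 is the ynol ether of a phenol with two ortho substituents. Both are sensitive and need several steps each. Rings D and F would need the same annulation with ever larger ynol ethers, or a return to couplings.
- Comparison: the chosen route draws every ring from a purchasable benzene derivative (1, 7, 10 and 20) and needs a sensitive intermediate, the aryne, only once.

**Alternative 3: ring E by Moore rearrangement of a squarate adduct.** Ring E is cut at one C–C bond back to the vinylcyclobutenone A6. Thermal ring opening to a dienylketene and six-electron closure should give the phenol A7.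
- For: the pentaoxygenated ring forms with complete regiocontrol and with the C6 oxygen already present as a free hydroxyl, so no carbon–iodine bond has to be turned into a carbon–oxygen bond. On that point it is stronger than the aryne route.
- Against: the hydroxyl of A7 sits between an aryloxy and a methoxy group and is the nucleophile for the next ether bond, which is the hindered-phenol coupling the chosen route avoids. Each of rings C, E and G would cost a squarate sequence of four to five steps with a 2-aryloxyvinyl metal reagent of growing size.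
- Comparison: the chosen route makes each such ring from an aromatic precursor in one or two steps and places the hindered carbon on the electrophile.

Key step: step 14

## Route

Step 1
Reactants: 1 3,4,5-trimethoxyphenol
Product: 2 2-bromo-3,4,5-trimethoxyphenol
Conditions: NBS (1.0 equiv), CH2Cl2, −78 → 0 °C
Reagents that add atoms: N-bromosuccinimide, O=C1CCC(=O)N1Br
Why: Electrophilic bromination of an activated phenol; the para position is blocked by a methoxy group and the two ortho positions are equivalent, so one equivalent of NBS at low temperature should stop at the monobromide.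

Step 2
Reactants: 2 2-bromo-3,4,5-trimethoxyphenol
Product: 3 (2-bromo-3,4,5-trimethoxyphenoxy)trimethylsilane
Conditions: HMDS, THF, 65 °C; concentrate
Reagents that add atoms: hexamethyldisilazane, C[Si](C)(C)N[Si](C)(C)C
Why: O-Silylation of the phenol with HMDS, with ammonia as the only by-product, prepares the silyl migration of the next step.

Step 3
Reactants: 3 (2-bromo-3,4,5-trimethoxyphenoxy)trimethylsilane
Product: 6 3,4,5-trimethoxy-2-(trimethylsilyl)phenyl trifluoromethanesulfonate, via aryllithium 4 (not isolated), via lithium 3,4,5-trimethoxy-2-(trimethylsilyl)phenoxide 5 (not isolated)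
Conditions: n-BuLi (1.1 equiv), THF, −78 °C; then Tf2O (1.2 equiv), −78 °C → rt
Reagents that add atoms: triflic anhydride, O=S(=O)(OS(=O)(=O)C(F)(F)F)C(F)(F)F
Why: Bromine–lithium exchange gives 4, which undergoes the anionic 1,3 shift of silicon from oxygen to carbon (retro-Brook rearrangement) to phenoxide 5; triflation of 5 gives the ortho-silylaryl triflate, the standard fluoride-triggered aryne precursor.

Step 4
Reactants: 1 3,4,5-trimethoxyphenol, 7 4-bromo-3,5-dimethoxybenzaldehyde
Product: 8 3,5-dimethoxy-4-(3,4,5-trimethoxyphenoxy)benzaldehyde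
Conditions: CuI (20 mol %), picolinic acid (40 mol %), K3PO4, DMSO, 100 °C, argon
Reagents that add atoms: none
Why: Ullmann diaryl ether synthesis; the para formyl group activates the carbon–bromine bond of 7 towards copper, the hydroxyl of 1 has two free ortho positions, and the non-enolisable aldehyde is inert to phosphate in DMSO.

Step 5
Reactants: 8 3,5-dimethoxy-4-(3,4,5-trimethoxyphenoxy)benzaldehyde
Product: 9 4-(2-iodo-3,4,5-trimethoxyphenoxy)-3,5-dimethoxybenzaldehyde
Conditions: NIS (1.05 equiv), TFA (cat.), MeCN, 0 °C → rt, dark
Reagents that add atoms: N-iodosuccinimide, O=C1CCC(=O)N1I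
Why: Electrophilic aromatic iodination; the trimethoxyphenoxy ring is far more nucleophilic than the formyl-bearing ring and its two free positions are equivalent, so one equivalent of NIS should give the monoiodide ortho to the ether oxygen.

Step 6
Reactants: 10 syringaldehyde (4-hydroxy-3,5-dimethoxybenzaldehyde)
Product: 11 4-(benzyloxy)-3,5-dimethoxybenzaldehyde
Conditions: BnBr, K2CO3, DMF, 60 °C
Reagents that add atoms: benzyl bromide, BrCc1ccccc1
Why: Williamson etherification of the phenol; benzyl is chosen because hydrogenolysis later removes it beside 18 methyl ethers.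

Step 7
Reactants: 11 4-(benzyloxy)-3,5-dimethoxybenzaldehyde
Product: 13 4-(benzyloxy)-3,5-dimethoxyphenol, via 4-(benzyloxy)-3,5-dimethoxyphenyl formate 12 (not isolated)
Conditions: mCPBA, CH2Cl2, 0 °C → rt; NaHCO3 wash; then K2CO3 (cat.), MeOH, rt
Reagents that add atoms: meta-chloroperbenzoic acid, OOC(=O)c1cccc(Cl)c1
Why: Baeyer–Villiger oxidation of an electron-rich benzaldehyde (Dakin-type); the trioxygenated aryl group migrates in preference to hydride to give formate 12, which mild methanolysis cleaves.

Step 8
Reactants: 9 4-(2-iodo-3,4,5-trimethoxyphenoxy)-3,5-dimethoxybenzaldehyde, 13 4-(benzyloxy)-3,5-dimethoxyphenol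
Product: 14 4-{2-[4-(benzyloxy)-3,5-dimethoxyphenoxy]-3,4,5-trimethoxyphenoxy}-3,5-dimethoxybenzaldehyde (three-ring aldehyde D–E–F)
Conditions: CuI (20 mol %), picolinic acid (40 mol %), K3PO4, DMSO, 90 °C, argon
Reagents that add atoms: none
Why: Ullmann diaryl ether synthesis; the hydroxyl of 13 has two free ortho positions and the iodide of 9 lies between two oxygen substituents, the arrangement in which the hindered partner is best placed as the electrophile. The non-enolisable aldehyde and the benzyl ether are inert to phosphate in DMSO.

Step 9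
Reactants: 14 three-ring aldehyde D–E–F
Product: 16 4-{2-[4-(benzyloxy)-3,5-dimethoxyphenoxy]-3,4,5-trimethoxyphenoxy}-3,5-dimethoxyphenol (three-ring phenol D–E–F), via formate of the three-ring phenol 15 (not isolated)
Conditions: mCPBA, CH2Cl2, 0 °C → rt; NaHCO3 wash; then K2CO3 (cat.), MeOH, rt
Reagents that add atoms: meta-chloroperbenzoic acid, OOC(=O)c1cccc(Cl)c1
Why: Baeyer–Villiger oxidation as in step 7; the 4-aryloxy-3,5-dimethoxyphenyl group is electronically the same migrating group, and methanolysis of formate 15 frees the hydroxyl on C1 of ring D.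

Step 10
Reactants: 9 4-(2-iodo-3,4,5-trimethoxyphenoxy)-3,5-dimethoxybenzaldehyde, 16 three-ring phenol D–E–F
Product: 17 five-ring aldehyde B–C–D–E–F (formyl on C1 of ring B; benzyl ether on C4 of ring F; all other oxygens methylated)
Conditions: CuI (20 mol %), picolinic acid (40 mol %), K3PO4, DMSO, 90 °C, argon
Reagents that add atoms: none
Why: Ullmann diaryl ether synthesis of the same type as step 8, forming the bond from C6 of ring C to the oxygen on C1 of ring D.

Step 11
Reactants: 17 five-ring aldehyde B–C–D–E–F
Product: 19 five-ring phenol B–C–D–E–F (free hydroxyl on C1 of ring B; benzyl ether on C4 of ring F), via formate of the five-ring phenol 18 (not isolated)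
Conditions: mCPBA, CH2Cl2, 0 °C → rt; NaHCO3 wash; then K2CO3 (cat.), MeOH, rt
Reagents that add atoms: meta-chloroperbenzoic acid, OOC(=O)c1cccc(Cl)c1
Why: Baeyer–Villiger oxidation as in steps 7 and 9; the aldehyde is the only group that a peracid converts quickly at 0 °C.

Step 12
Reactants: 19 five-ring phenol B–C–D–E–F, 20 2-iodo-1,3,5-trimethoxybenzene
Product: 21 six-ring benzyl ether A–B–C–D–E–F (benzyl ether on C4 of ring F; all other oxygens methylated)
Conditions: CuI (20 mol %), picolinic acid (40 mol %), K3PO4, DMSO, 90 °C, argon
Reagents that add atoms: none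
Why: Ullmann diaryl ether synthesis; the iodide of 20 lies between two methoxy groups, a partner type on which copper couplings of polymethoxylated rings are established, and the hydroxyl of 19 has two free ortho positions.

Step 13
Reactants: 21 six-ring benzyl ether A–B–C–D–E–F
Product: 22 six-ring phenol A–B–C–D–E–F (free hydroxyl on C4 of ring F between two methoxy groups; all other oxygens methylated)
Conditions: H2 (1 atm), Pd/C (palladium on carbon), EtOAc/MeOH, rt
Reagents that add atoms: none
Why: Hydrogenolysis of the benzyl ether; methyl ethers and diaryl ethers are inert and the molecule holds no other reducible group.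

Step 14
Reactants: 22 six-ring phenol A–B–C–D–E–F, 6 3,4,5-trimethoxy-2-(trimethylsilyl)phenyl trifluoromethanesulfonate
Product: 25 seven-ring aryl iodide A–B–C–D–E–F–G (iodine on C6 of ring G; all oxygens methylated), via potassium phenoxide of the six-ring phenol 23 (not isolated), via 3,4,5-trimethoxybenzyne 24 (not isolated)
Conditions: KH (1.05 equiv), THF, 0 °C; then C4F9I (3 equiv), 6 (2 equiv), KF, 18-crown-6, THF, 0 °C → rt, dark, slow argon stream
Reagents that add atoms: nonafluoro-1-iodobutane, FC(F)(F)C(F)(F)C(F)(F)C(F)(F)I
Why: Proposed new method: KH turns 22 into the potassium phenoxide 23 with loss of H2, so that no O–H proton remains, and fluoride then removes the silyl group of 6 with loss of triflate to give aryne 24. The phenoxide oxygen adds to the aryne carbon that becomes C1 of ring G, the one remote from the flanking methoxy group; that group distorts the triple bond so that the remote carbon is the more electrophilic one, the carbanion develops on C6 between the oxygens on C1 and C5, and the bulk of 23 favours the same carbon. The aryl anion then attacks iodine of C4F9I in a halophilic substitution that forms the C6–I bond; the perfluorobutyl anion loses fluoride, which releases more 24, and leaves as gaseous perfluorobut-1-ene, chosen so that the spent donor does not stay in solution as an electrophile for 23. The closest known reactions are the O-arylation of phenols by arynes from ortho-silylaryl triflates and aryne three-component couplings in which the aryl anion formed by addition of a nucleophile is iodinated by a perfluoroalkyl iodide or an iodoalkyne; the combination of a phenoxide with iodine capture is new. No ring is closed and no stereocentre is formed. The step needs O-arylation over C-arylation, secured because both ortho positions and the para position of the ring F phenoxide are substituted; it needs regiocontrol on the aryne, secured by the methoxy group that ends on C5 of ring G; and it needs iodination ahead of protonation, secured by the hydride base, THF in place of acetonitrile and an excess of donor.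

Step 15
Reactants: 25 seven-ring aryl iodide A–B–C–D–E–F–G, 1 3,4,5-trimethoxyphenol
Product: 26 permethylated eight-ring ether A–B–C–D–E–F–G–H (henicosamethyl ether of the target)
Conditions: CuI (20 mol %), picolinic acid (40 mol %), K3PO4, DMSO, 90 °C, argon
Reagents that add atoms: none
Why: Ullmann diaryl ether synthesis; the iodide on C6 of ring G lies between an aryloxy and a methoxy group as in 9, and the hydroxyl of 1 has two free ortho positions.

Step 16
Reactants: 26 permethylated eight-ring ether A–B–C–D–E–F–G–H
Product: 27 target CNP0206369.0 (eight-ring ether with 21 free hydroxyl groups)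
Conditions: BBr3 (excess), CH2Cl2, −78 °C → rt; then MeOH/H2O, 0 °C, argon
Reagents that add atoms: none
Why: Lewis-acid cleavage of aryl methyl ethers; bromide attacks only the methyl carbons of the boron-complexed ethers, so the seven diaryl ether bonds, which offer no saturated carbon, should stay intact.

## Compound list

1 | 3,4,5-trimethoxyphenol | COc1cc(O)cc(OC)c1OC | starting material
2 | 2-bromo-3,4,5-trimethoxyphenol | COc1cc(O)c(Br)c(OC)c1OC | intermediate
3 | (2-bromo-3,4,5-trimethoxyphenoxy)trimethylsilane | COc1cc(O[Si](C)(C)C)c(Br)c(OC)c1OC | intermediate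
4 | [2,3,4-trimethoxy-6-(trimethylsilyloxy)phenyl]lithium (aryllithium) | COc1cc(O[Si](C)(C)C)c([Li])c(OC)c1OC | intermediate (not isolated)
5 | lithium 3,4,5-trimethoxy-2-(trimethylsilyl)phenoxide | COc1cc([O-])c([Si](C)(C)C)c(OC)c1OC.[Li+] | intermediate (not isolated)
6 | 3,4,5-trimethoxy-2-(trimethylsilyl)phenyl trifluoromethanesulfonate | COc1cc(OS(=O)(=O)C(F)(F)F)c([Si](C)(C)C)c(OC)c1OC | intermediate
7 | 4-bromo-3,5-dimethoxybenzaldehyde | COc1cc(C=O)cc(OC)c1Br | starting material
8 | 3,5-dimethoxy-4-(3,4,5-trimethoxyphenoxy)benzaldehyde | COc1cc(C=O)cc(OC)c1Oc1cc(OC)c(OC)c(OC)c1 | intermediate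
9 | 4-(2-iodo-3,4,5-trimethoxyphenoxy)-3,5-dimethoxybenzaldehyde | COc1cc(C=O)cc(OC)c1Oc1cc(OC)c(OC)c(OC)c1I | intermediate
10 | syringaldehyde (4-hydroxy-3,5-dimethoxybenzaldehyde) | COc1cc(C=O)cc(OC)c1O | starting material
11 | 4-(benzyloxy)-3,5-dimethoxybenzaldehyde | COc1cc(C=O)cc(OC)c1OCc1ccccc1 | intermediate
12 | 4-(benzyloxy)-3,5-dimethoxyphenyl formate | COc1cc(OC=O)cc(OC)c1OCc1ccccc1 | intermediate (not isolated)
13 | 4-(benzyloxy)-3,5-dimethoxyphenol | COc1cc(O)cc(OC)c1OCc1ccccc1 | intermediate
14 | three-ring aldehyde D–E–F, 4-{2-[4-(benzyloxy)-3,5-dimethoxyphenoxy]-3,4,5-trimethoxyphenoxy}-3,5-dimethoxybenzaldehyde | COc1cc(C=O)cc(OC)c1Oc1cc(OC)c(OC)c(OC)c1Oc1cc(OC)c(OCc2ccccc2)c(OC)c1 | intermediate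
15 | formate of the three-ring phenol D–E–F | COc1cc(OC=O)cc(OC)c1Oc1cc(OC)c(OC)c(OC)c1Oc1cc(OC)c(OCc2ccccc2)c(OC)c1 | intermediate (not isolated)
16 | three-ring phenol D–E–F, 4-{2-[4-(benzyloxy)-3,5-dimethoxyphenoxy]-3,4,5-trimethoxyphenoxy}-3,5-dimethoxyphenol | COc1cc(O)cc(OC)c1Oc1cc(OC)c(OC)c(OC)c1Oc1cc(OC)c(OCc2ccccc2)c(OC)c1 | intermediate
17 | five-ring aldehyde B–C–D–E–F (formyl on C1 of ring B, benzyl ether on C4 of ring F) | COc1cc(C=O)cc(OC)c1Oc1cc(OC)c(OC)c(OC)c1Oc1cc(OC)c(Oc2cc(OC)c(OC)c(OC)c2Oc2cc(OC)c(OCc3ccccc3)c(OC)c2)c(OC)c1 | intermediate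
18 | formate of the five-ring phenol B–C–D–E–F | COc1cc(OC=O)cc(OC)c1Oc1cc(OC)c(OC)c(OC)c1Oc1cc(OC)c(Oc2cc(OC)c(OC)c(OC)c2Oc2cc(OC)c(OCc3ccccc3)c(OC)c2)c(OC)c1 | intermediate (not isolated)
19 | five-ring phenol B–C–D–E–F (hydroxyl on C1 of ring B, benzyl ether on C4 of ring F) | COc1cc(O)cc(OC)c1Oc1cc(OC)c(OC)c(OC)c1Oc1cc(OC)c(Oc2cc(OC)c(OC)c(OC)c2Oc2cc(OC)c(OCc3ccccc3)c(OC)c2)c(OC)c1 | intermediate
20 | 2-iodo-1,3,5-trimethoxybenzene | COc1cc(OC)c(I)c(OC)c1 | starting material
21 | six-ring benzyl ether A–B–C–D–E–F (benzyl ether on C4 of ring F) | COc1cc(OC)c(Oc2cc(OC)c(Oc3cc(OC)c(OC)c(OC)c3Oc3cc(OC)c(Oc4cc(OC)c(OC)c(OC)c4Oc4cc(OC)c(OCc5ccccc5)c(OC)c4)c(OC)c3)c(OC)c2)c(OC)c1 | intermediate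
22 | six-ring phenol A–B–C–D–E–F (free hydroxyl on C4 of ring F) | COc1cc(OC)c(Oc2cc(OC)c(Oc3cc(OC)c(OC)c(OC)c3Oc3cc(OC)c(Oc4cc(OC)c(OC)c(OC)c4Oc4cc(OC)c(O)c(OC)c4)c(OC)c3)c(OC)c2)c(OC)c1 | intermediate
23 | potassium phenoxide of the six-ring phenol | COc1cc(OC)c(Oc2cc(OC)c(Oc3cc(OC)c(OC)c(OC)c3Oc3cc(OC)c(Oc4cc(OC)c(OC)c(OC)c4Oc4cc(OC)c([O-])c(OC)c4)c(OC)c3)c(OC)c2)c(OC)c1.[K+] | intermediate (not isolated)
24 | 3,4,5-trimethoxybenzyne (1,2-didehydro-3,4,5-trimethoxybenzene) | COC1=C(OC)C(OC)=CC#C1 | intermediate (not isolated)
25 | seven-ring aryl iodide A–B–C–D–E–F–G (iodine on C6 of ring G) | COc1cc(OC)c(Oc2cc(OC)c(Oc3cc(OC)c(OC)c(OC)c3Oc3cc(OC)c(Oc4cc(OC)c(OC)c(OC)c4Oc4cc(OC)c(Oc5cc(OC)c(OC)c(OC)c5I)c(OC)c4)c(OC)c3)c(OC)c2)c(OC)c1 | intermediate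
26 | permethylated eight-ring ether A–B–C–D–E–F–G–H | COc1cc(OC)c(Oc2cc(OC)c(Oc3cc(OC)c(OC)c(OC)c3Oc3cc(OC)c(Oc4cc(OC)c(OC)c(OC)c4Oc4cc(OC)c(Oc5cc(OC)c(OC)c(OC)c5Oc5cc(OC)c(OC)c(OC)c5)c(OC)c4)c(OC)c3)c(OC)c2)c(OC)c1 | intermediate
27 | CNP0206369.0 | Oc1cc(O)c(Oc2cc(O)c(Oc3cc(O)c(O)c(O)c3Oc3cc(O)c(Oc4cc(O)c(O)c(O)c4Oc4cc(O)c(Oc5cc(O)c(O)c(O)c5Oc5cc(O)c(O)c(O)c5)c(O)c4)c(O)c3)c(O)c2)c(O)c1 | target

## Step count and least certain steps

Total step count: 16. Longest linear sequence: 11 steps (steps 4, 5 and 8 to 16, from 1 and 7 to 27). Steps 1 to 3 (aryne precursor 6) and steps 6 and 7 (ring F phenol 13) are side branches.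

**Step 14 (key step, proposed new method).** The most likely failures are protonation of the aryl anion before iodine transfer, which would leave ring G without its handle, and attack of the phenoxide on the perfluoroalkene released by the spent donor. Consumption of the aryne by other anions in the flask is a third risk. The fallback uses only the known operations of steps 7 to 12 and builds rings G and H first. It sets out from 9 and 1 and comes back at 26. 9 and 1 are joined by the copper coupling of step 8 (CuI, picolinic acid, K3PO4, DMSO, 90 °C) to the three-ring aldehyde F–G–H F1. Peracid oxidation as in step 7 gives the formate of the three-ring phenol F2, and methanolysis gives the three-ring phenol F–G–H F3. F3 then takes the place of 13: coupling with 9 gives the five-ring aldehyde D–E–F–G–H F4, and oxidation through the formate of the five-ring phenol F5 gives the five-ring phenol D–E–F–G–H F6. Coupling of F6 with 9 gives the seven-ring aldehyde B–C–D–E–F–G–H F7, and oxidation through the formate of the seven-ring phenol F8 gives the seven-ring phenol B–C–D–E–F–G–H F9. Coupling of F9 with 20 as in step 12 gives 26.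

**Step 15.** The carbon–iodine bond of 25 lies between two oxygen substituents on a large, electron-rich substrate. Slow copper insertion and reductive loss of iodine are the likely failures. The fallback inverts the polarity, setting out from 25 and coming back at 26. Direct hydroxylation of the iodide (Pd2(dba)3, t-BuXPhos, KOH, dioxane/H2O, 100 °C) would give the seven-ring phenol A–B–C–D–E–F–G F10 with a hydroxyl on C6 of ring G. Its phenoxide is then arylated with aryne 24 released from 6 (CsF, MeCN, rt) with proton capture, the known O-arylation of phenols by arynes from ortho-silylaryl triflates, which builds ring H directly.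

**Step 11.** The peracid may oxidise the two pentaoxygenated rings of 17, or hydride may migrate in place of the aryl group and give the acid. The fallback moves the oxidation to the small block and makes the unmasking on the five-ring compound an acetal cleavage. It sets out from 9 and 16 and comes back at 19. 9 is oxidised with H2O2 and catalytic H2SO4 in MeOH, which should leave the aryl iodide alone, through the iodinated aryl formate F11 to the iodophenol F12. F12 is protected with MOMCl and i-Pr2NEt as the iodinated methoxymethyl ether F13. F13 is coupled with 16 under the conditions of step 10 to the five-ring methoxymethyl ether B–C–D–E–F F14, and HCl in MeOH cleaves F14 to 19.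

**Step 16.** Twenty-one ether cleavages must all go to completion, and the free polyphenol may oxidise during isolation. The fallback separates purification from deprotection, setting out from 26 and coming back at 27. The crude product of the BBr3 reaction is acetylated (Ac2O, pyridine) to the henicosaacetate of 27 F15, which is stable to air and chromatography, so that incompletely demethylated material can be removed. Acid methanolysis (HCl in MeOH, argon) then releases 27.

## Further compounds

F1 | step 14 | three-ring aldehyde F–G–H, 3,5-dimethoxy-4-[3,4,5-trimethoxy-2-(3,4,5-trimethoxyphenoxy)phenoxy]benzaldehyde | COc1cc(C=O)cc(OC)c1Oc1cc(OC)c(OC)c(OC)c1Oc1cc(OC)c(OC)c(OC)c1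
F2 | step 14 | formate of the three-ring phenol F–G–H | COc1cc(OC=O)cc(OC)c1Oc1cc(OC)c(OC)c(OC)c1Oc1cc(OC)c(OC)c(OC)c1
F3 | step 14 | three-ring phenol F–G–H, 3,5-dimethoxy-4-[3,4,5-trimethoxy-2-(3,4,5-trimethoxyphenoxy)phenoxy]phenol | COc1cc(O)cc(OC)c1Oc1cc(OC)c(OC)c(OC)c1Oc1cc(OC)c(OC)c(OC)c1
F4 | step 14 | five-ring aldehyde D–E–F–G–H (formyl on C1 of ring D) | COc1cc(C=O)cc(OC)c1Oc1cc(OC)c(OC)c(OC)c1Oc1cc(OC)c(Oc2cc(OC)c(OC)c(OC)c2Oc2cc(OC)c(OC)c(OC)c2)c(OC)c1
F5 | step 14 | formate of the five-ring phenol D–E–F–G–H | COc1cc(OC=O)cc(OC)c1Oc1cc(OC)c(OC)c(OC)c1Oc1cc(OC)c(Oc2cc(OC)c(OC)c(OC)c2Oc2cc(OC)c(OC)c(OC)c2)c(OC)c1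
F6 | step 14 | five-ring phenol D–E–F–G–H (hydroxyl on C1 of ring D) | COc1cc(O)cc(OC)c1Oc1cc(OC)c(OC)c(OC)c1Oc1cc(OC)c(Oc2cc(OC)c(OC)c(OC)c2Oc2cc(OC)c(OC)c(OC)c2)c(OC)c1
F7 | step 14 | seven-ring aldehyde B–C–D–E–F–G–H (formyl on C1 of ring B) | COc1cc(C=O)cc(OC)c1Oc1cc(OC)c(OC)c(OC)c1Oc1cc(OC)c(Oc2cc(OC)c(OC)c(OC)c2Oc2cc(OC)c(Oc3cc(OC)c(OC)c(OC)c3Oc3cc(OC)c(OC)c(OC)c3)c(OC)c2)c(OC)c1
F8 | step 14 | formate of the seven-ring phenol B–C–D–E–F–G–H | COc1cc(OC=O)cc(OC)c1Oc1cc(OC)c(OC)c(OC)c1Oc1cc(OC)c(Oc2cc(OC)c(OC)c(OC)c2Oc2cc(OC)c(Oc3cc(OC)c(OC)c(OC)c3Oc3cc(OC)c(OC)c(OC)c3)c(OC)c2)c(OC)c1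
F9 | step 14 | seven-ring phenol B–C–D–E–F–G–H (hydroxyl on C1 of ring B) | COc1cc(O)cc(OC)c1Oc1cc(OC)c(OC)c(OC)c1Oc1cc(OC)c(Oc2cc(OC)c(OC)c(OC)c2Oc2cc(OC)c(Oc3cc(OC)c(OC)c(OC)c3Oc3cc(OC)c(OC)c(OC)c3)c(OC)c2)c(OC)c1
F10 | step 15 | seven-ring phenol A–B–C–D–E–F–G (hydroxyl on C6 of ring G) | COc1cc(OC)c(Oc2cc(OC)c(Oc3cc(OC)c(OC)c(OC)c3Oc3cc(OC)c(Oc4cc(OC)c(OC)c(OC)c4Oc4cc(OC)c(Oc5cc(OC)c(OC)c(OC)c5O)c(OC)c4)c(OC)c3)c(OC)c2)c(OC)c1
F11 | step 11 | 4-(2-iodo-3,4,5-trimethoxyphenoxy)-3,5-dimethoxyphenyl formate | COc1cc(OC=O)cc(OC)c1Oc1cc(OC)c(OC)c(OC)c1I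
F12 | step 11 | 4-(2-iodo-3,4,5-trimethoxyphenoxy)-3,5-dimethoxyphenol | COc1cc(O)cc(OC)c1Oc1cc(OC)c(OC)c(OC)c1I
F13 | step 11 | 2-(2-iodo-3,4,5-trimethoxyphenoxy)-1,3-dimethoxy-5-(methoxymethoxy)benzene | COCOc1cc(OC)c(Oc2cc(OC)c(OC)c(OC)c2I)c(OC)c1
F14 | step 11 | five-ring methoxymethyl ether B–C–D–E–F (methoxymethyl ether on C1 of ring B, benzyl ether on C4 of ring F) | COCOc1cc(OC)c(Oc2cc(OC)c(OC)c(OC)c2Oc2cc(OC)c(Oc3cc(OC)c(OC)c(OC)c3Oc3cc(OC)c(OCc4ccccc4)c(OC)c3)c(OC)c2)c(OC)c1
F15 | step 16 | henicosaacetate of 27 | CC(=O)Oc1cc(OC(C)=O)c(Oc2cc(OC(C)=O)c(Oc3cc(OC(C)=O)c(OC(C)=O)c(OC(C)=O)c3Oc3cc(OC(C)=O)c(Oc4cc(OC(C)=O)c(OC(C)=O)c(OC(C)=O)c4Oc4cc(OC(C)=O)c(Oc5cc(OC(C)=O)c(OC(C)=O)c(OC(C)=O)c5Oc5cc(OC(C)=O)c(OC(C)=O)c(OC(C)=O)c5)c(OC(C)=O)c4)c(OC(C)=O)c3)c(OC(C)=O)c2)c(OC(C)=O)c1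
A1 | alternative 1 | methyl 6-[4-(benzyloxy)-3,5-dimethoxyphenoxy]-3,5-dioxohexanoate | COC(=O)CC(=O)CC(=O)COc1cc(OC)c(OCc2ccccc2)c(OC)c1
A2 | alternative 1 | 2-[4-(benzyloxy)-3,5-dimethoxyphenoxy]benzene-1,3,5-triol | Oc1cc(O)c(Oc2cc(OC)c(OCc3ccccc3)c(OC)c2)c(O)c1
A3 | alternative 2 | 4-(2-bromo-3,4,5-trimethoxyphenoxy)-3-ethoxycyclobut-2-en-1-one (racemic) | CCOC1=CC(=O)C1Oc1cc(OC)c(OC)c(OC)c1Br
A4 | alternative 2 | 2-(ethynyloxy)-1,3,5-trimethoxybenzene | C#COc1c(OC)cc(OC)cc1OC
A5 | alternative 2 | 2-(2-bromo-3,4,5-trimethoxyphenoxy)-3-ethoxy-5-(2,4,6-trimethoxyphenoxy)phenol | CCOc1cc(Oc2c(OC)cc(OC)cc2OC)cc(O)c1Oc1cc(OC)c(OC)c(OC)c1Br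
A6 | alternative 3 | 4-{(Z)-2-[4-(benzyloxy)-2,6-dimethoxyphenoxy]ethenyl}-2,3,4-trimethoxycyclobut-2-en-1-one (racemic) | COC1=C(OC)C(OC)(/C=C\Oc2c(OC)cc(OCc3ccccc3)cc2OC)C1=O
A7 | alternative 3 | 2-[4-(benzyloxy)-2,6-dimethoxyphenoxy]-4,5,6-trimethoxyphenol | Oc1c(OC)c(OC)c(OC)cc1Oc1c(OC)cc(OCc2ccccc2)cc1OC
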